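**Retrosynthetic overview**

1. Numbering follows the clerodanes: ring C1–C10 with C5=C19H2, C4–CO2Me, C10H2, C8–CH3 (C17), quaternary C9 (C20, side chain C11–C12). The ring triene C19=C5–C4=C3–C2=C1 beside the C10 methylene is the ring-opened, [1,7]-hydrogen-shifted form of a cyclohexa-1,3-diene (ring A: C1–C5 plus C10). The ten-membered ring is therefore made last from trans-fused diene ester 24, which carries a temporary C5–C10 bond, by photochemical 6π ring opening and thermal [1,7]-H shift.
2. With C5–C10 in place, C7–C8 is a bond of a six-membered ring B. It is closed by a hydrogen-atom-transfer radical cyclisation: the C9 vinyl group (C8=C17, the latent C8H–CH3 unit next to quaternary C9) adds as a C8 radical to the tosylhydrazone of the C7 aldehyde, which then leaves as sulfinate and N2, so C7 ends as CH2.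
3. Ring A dienoate from the C4 ketone and an axial C2 silyloxy group (from (S)-carvone by Criegee rearrangement; it also steers the C9–C10 bond): E1cB to the enone, dienyl triflate, methoxycarbonylation.
4. C9–C10 by Mukaiyama–Michael addition of the silyl ketene acetal of γ-lactone 4 (C8 as lactone carbonyl tied to O12, a temporary ring that relays C12 to C9) to enone 9. Lactol formation and Wittig reaction then turn C8 into the vinyl group and free O12 for the ester. C5 is set by enolate prenylation (prenyl = masked C6–C7 aldehyde).
5. Ring order: furan and ring A are bought; temporary γ-lactone (step 2, opened in step 8); ring B (step 12); ring A is opened into the ten-membered ring (step 15).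

Key step: step 12

Assumption: (R)-2-methylbutanoic acid (14) is bought as the single enantiomer.

**Route**

Step 1
Reactants: 1 1-(furan-3-yl)ethan-1-one
Product: 2 methyl 4-(furan-3-yl)-2-methyl-4-oxobutanoate (racemic)
Conditions: LiN(i-Pr)2, THF, −78 °C; then methyl 2-bromopropanoate, DMPU, −78 → 0 °C
Reagents that add atoms: methyl 2-bromopropanoate, CC(Br)C(=O)OC
Why: The kinetic lithium enolate of the methyl ketone should displace bromide from the activated α-bromo ester (enolate alkylation), joining C12, C11, C9, C20 and the future C8 carbonyl; the α-methyl center may stay racemic because it is enolised again in step 6.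

Step 2
Reactants: 2 methyl 4-(furan-3-yl)-2-methyl-4-oxobutanoate
Product: 4 (5R)-5-(furan-3-yl)-3-methyldihydrofuran-2(3H)-one, via hydroxy ester 3 (not isolated)
Conditions: (S)-2-methyl-CBS-oxazaborolidine (cat.), BH3·SMe2, THF, −20 °C; then TsOH (cat.), PhMe, rt
Reagents that add atoms: none
Why: Corey–Bakshi–Shibata reduction should deliver hydride to the face of the aryl ketone that gives the (R)-carbinol (furyl as the large group, same sense as acetophenone with the (S)-catalyst), which sets C12, and acid then closes the γ-lactone by transesterification.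

Step 3
Reactants: 5 (S)-carvone
Product: 7 (S)-5-acetoxy-2-methylcyclohex-2-en-1-one, via methoxy hydroperoxide 6 (not isolated)
Conditions: O3, CH2Cl2/MeOH, −78 °C; then Ac2O, Et3N, DMAP (cat.), 0 °C → rt
Reagents that add atoms: ozone, [O-][O+]=O; methanol, CO
Why: Ozone should attack the electron-rich isopropenyl group in preference to the enone, methanol traps the carbonyl oxide as hydroperoxide 6, and its acetylation triggers the Criegee rearrangement (migration of the ring carbon to oxygen with retention), so the acetate takes the place of the isopropenyl group without change of configuration.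

Step 4
Reactants: 7 (S)-5-acetoxy-2-methylcyclohex-2-en-1-one
Product: 8 (S)-5-hydroxy-2-methylcyclohex-2-en-1-one
Conditions: K2CO3 (cat.), MeOH, 0 °C, short reaction time
Reagents that add atoms: none
Why: Base-catalysed transesterification removes the acetate; low temperature and short contact should keep the β-hydroxy enone from dehydrating.

Step 5
Reactants: 8 (S)-5-hydroxy-2-methylcyclohex-2-en-1-one
Product: 9 (S)-5-(tert-butyldimethylsilyloxy)-2-methylcyclohex-2-en-1-one
Conditions: t-BuMe2SiCl, imidazole, DMF, 0 °C → rt
Reagents that add atoms: tert-butyldimethylsilyl chloride, CC(C)(C)[Si](C)(C)Cl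
Why: Standard silylation gives a robust ether that serves as facial control element in step 6 and as the latent C2=C3 unsaturation used in step 13.

Step 6
Reactants: 4 (5R)-5-(furan-3-yl)-3-methyldihydrofuran-2(3H)-one; 9 (S)-5-(tert-butyldimethylsilyloxy)-2-methylcyclohex-2-en-1-one
Product: 11 triethylsilyl enol ether of the Michael adduct (lactone C9 joined to ring A C10), via silyl ketene acetal 10 (not isolated)
Conditions: Et3SiOTf, Et3N, CH2Cl2, 0 °C; then 9, −78 → −40 °C
Reagents that add atoms: triethylsilyl trifluoromethanesulfonate, CC[Si](CC)(CC)OS(=O)(=O)C(F)(F)F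
Why: Soft enolisation gives the tetrasubstituted silyl ketene acetal 10, which should add to the silyl-triflate-activated enone in a Mukaiyama–Michael reaction with silyl transfer to the enolate oxygen; C9 forms on the face of the five-membered ring anti to the furyl group and C10 on the enone face anti to the C2 silyloxy group (trans-3,5 addition, as with carvone), so both new centers follow from C12 and C2 and not from the relative topicity of approach.

Step 7
Reactants: 11 triethylsilyl enol ether of the Michael adduct
Product: 12 lactol (C8 hemiacetal, both anomers)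
Conditions: i-Bu2AlH, CH2Cl2, −78 °C; Rochelle salt work-up
Reagents that add atoms: none
Why: Partial reduction of a lactone to the lactol at low temperature is reliable, the silyl enol ether and the silyl ether are inert to the hydride, and the new hemiacetal center is of no consequence.

Step 8
Reactants: 12 lactol
Product: 13 C9 vinyl compound with free C12 hydroxyl
Conditions: Ph3PCH3Br, KOt-Bu, THF, 0 → 45 °C
Reagents that add atoms: methyltriphenylphosphonium bromide, C[P+](c1ccccc1)(c1ccccc1)c1ccccc1.[Br-]
Why: Wittig methylenation of the open hydroxy-aldehyde form of the lactol should convert C8 into the vinyl group (C8=C17) on quaternary C9 and release O12 as the free alcohol.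

Step 9
Reactants: 13 C9 vinyl compound with free C12 hydroxyl; 14 (R)-2-methylbutanoic acid
Product: 15 (R)-2-methylbutanoate ester at O12
Conditions: DCC, DMAP (cat.), CH2Cl2, 0 °C
Reagents that add atoms: none
Why: Steglich esterification acylates the only free hydroxyl, and low temperature with catalytic DMAP should leave the α-stereocenter of the acid and the silyl enol ether untouched.

Step 10
Reactants: 15 (R)-2-methylbutanoate ester at O12
Product: 16 2-methyl-2-prenyl ketone (C5 quaternary)
Conditions: (Me2N)3S+ Me3SiF2− (TASF), prenyl bromide, THF, −78 → 0 °C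
Reagents that add atoms: 1-bromo-3-methylbut-2-ene (prenyl bromide), CC(C)=CCBr
Why: Fluoride cleaves the enol silyl ether regiospecifically to the tetrasubstituted enolate, which should be C-alkylated on the face anti to the bulky C10 substituent (enolate alkylation), so C5 is set with the prenyl arm trans to C9, as a trans-decalin requires.

Step 11
Reactants: 16 2-methyl-2-prenyl ketone
Product: 18 keto aldehyde (CH2CHO arm on C5), via diol 17 (not isolated)
Conditions: OsO4 (cat.), NMO, acetone/H2O, 0 °C; then NaIO4, THF/H2O, rt
Reagents that add atoms: N-methylmorpholine N-oxide, C[N+]1([O-])CCOCC1; water, O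
Why: In this Lemieux–Johnson-type sequence the electron-rich trisubstituted prenyl alkene should be dihydroxylated in preference to the hindered vinyl group on quaternary C9 and to the furan, and periodate cleaves the diol to the C7 aldehyde.

Step 12
Reactants: 18 keto aldehyde
Product: 21 trans-fused decalone (ring B closed; 8R methyl), via tosylhydrazone 19 (not isolated), via cyclised sulfonylhydrazine 20 (not isolated)
Conditions: TsNHNH2, EtOH, rt; then Fe(acac)3, PhSiH3, 60 °C; then Et3N, 80 °C
Reagents that add atoms: none
Why: The aldehyde condenses selectively to tosylhydrazone 19, and the iron hydride formed from Fe(acac)3 and PhSiH3 transfers a hydrogen atom to the terminal carbon C17 of the C9 vinyl group, the only electron-neutral unconjugated alkene, so a secondary radical arises at C8 and C17 becomes the C8 methyl group. This radical adds to the hydrazone carbon C7 in a 6-exo-trig closure of ring B, the sulfonylhydrazinyl radical is reduced to 20, and triethylamine then expels p-toluenesulfinate to give a monoalkyl diazene that loses dinitrogen and leaves C7 as CH2. The closest known reaction type is the iron-hydride hydrogen-atom-transfer reductive alkylation of unactivated alkenes with N-tosylhydrazones, together with radical 6-exo cyclisations onto C=N acceptors. The new stereocenter C8 is set in a chair transition state in which ring B grows as the second chair of a trans-decalin: the fixed centers C5, C9 and C10 place C20 axial and C11 equatorial, and the methyl group of the planar C8 radical should take the pseudo-equatorial site, which gives C17 cis to C20 (8R). The step needs the addition to C=N to outrun premature reduction of the radical, its reversible addition to the hindered C4 ketone and attack on the furan; the fast, irreversible addition to the sulfonylhydrazone, the trans-disposed arms on ring A that pre-form the chair, and a low stationary radical concentration should secure this.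

Step 13
Reactants: 21 trans-fused decalone
Product: 23 ring A 1,3-dienyl triflate, via enone 22 (not isolated)
Conditions: KN(SiMe3)2 (2.1 equiv), THF, −78 → 0 °C; then PhNTf2, −78 °C → rt
Reagents that add atoms: N-phenyl-bis(trifluoromethanesulfonimide), O=S(=O)(N(c1ccccc1)S(=O)(=O)C(F)(F)F)C(F)(F)F
Why: The C3 enolate should expel the axial C2 silyloxide (E1cB) to give enone 22, whose γ-deprotonation at C1 (no α′ proton exists because C5 is quaternary) gives the extended dienolate that is O-sulfonylated to the dienyl triflate; the ketone-derived protons are far more acidic than the α-proton of the branched ester, which should therefore keep its configuration.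

Step 14
Reactants: 23 ring A 1,3-dienyl triflate
Product: 24 trans-fused cyclohexa-1,3-diene methyl ester (5R,8R,9S,10R,12R)
Conditions: Pd(OAc)2 (cat.), PPh3, CO (1 atm), MeOH, Et3N, DMF, 50 °C
Reagents that add atoms: carbon monoxide, [C-]#[O+]; methanol, CO
Why: Palladium-catalysed methoxycarbonylation of the dienyl triflate (oxidative addition, CO insertion, methanolysis) should give the ring A dienoate without touching any stereocenter.

Step 15
Reactants: 24 trans-fused cyclohexa-1,3-diene methyl ester
Product: 26 target CNP0305973.1, via ring-opened triene 25 (not isolated)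
Conditions: hν (300 nm), degassed Et2O, −20 °C, partial conversion with recycling of 24; then degassed isooctane, 60 °C, dark
Reagents that add atoms: none
Why: Irradiation into the dienoate band should open ring A by a conrotatory 6π electrocyclic reaction (the reaction type of provitamin D → previtamin D and of trans-fused hexalin dienes → cyclodeca-1,3,5-trienes), the four-carbon tether allowing only the mode that turns C6 and C9 outward so that C19 lies inside the triene, and warming in the dark then moves a C19 hydrogen to C10 by the antarafacial [1,7] sigmatropic shift known from previtamin D → vitamin D, which creates C5=C19 and, from the s-cis single bonds of the helical triene, the Z-C1=C2 and ring-cis C3=C4 bonds; C5 and C10 become planar or CH2, and C8, C9, C12 and the ester center are not touched.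

**Compound list**

1 | 1-(furan-3-yl)ethan-1-one | CC(=O)c1ccoc1 | starting material
2 | methyl 4-(furan-3-yl)-2-methyl-4-oxobutanoate (racemic) | COC(=O)C(C)CC(=O)c1ccoc1 | intermediate
3 | methyl (4R)-4-(furan-3-yl)-4-hydroxy-2-methylbutanoate (both C2 epimers) | COC(=O)C(C)C[C@@H](O)c1ccoc1 | intermediate
4 | (5R)-5-(furan-3-yl)-3-methyldihydrofuran-2(3H)-one (both C3 epimers) | CC1C[C@H](c2ccoc2)OC1=O | intermediate
5 | (S)-carvone | CC1=CC[C@H](C(C)=C)CC1=O | starting material
6 | (S)-5-(2-hydroperoxy-2-methoxypropan-2-yl)-2-methylcyclohex-2-en-1-one | CC1=CC[C@H](C(C)(OC)OO)CC1=O | intermediate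
7 | (S)-5-acetoxy-2-methylcyclohex-2-en-1-one | CC1=CC[C@H](OC(C)=O)CC1=O | intermediate
8 | (S)-5-hydroxy-2-methylcyclohex-2-en-1-one | CC1=CC[C@H](O)CC1=O | intermediate
9 | (S)-5-(tert-butyldimethylsilyloxy)-2-methylcyclohex-2-en-1-one | CC1=CC[C@H](O[Si](C)(C)C(C)(C)C)CC1=O | intermediate
10 | (R)-triethyl{[5-(furan-3-yl)-3-methyl-4,5-dihydrofuran-2-yl]oxy}silane | CC1=C(O[Si](CC)(CC)CC)O[C@@H](c2ccoc2)C1 | intermediate
11 | Michael adduct as triethylsilyl enol ether: γ-lactone (C8=O, O12) whose quaternary C9 is bonded to C10 of the C4-silyloxy-C5-methyl cyclohexene; C9–C10 bond trans to the C2 silyloxy group and trans to the furyl group across the lactone | CC1=C(O[Si](CC)(CC)CC)C[C@@H](O[Si](C)(C)C(C)(C)C)C[C@@H]1[C@@]1(C)C[C@H](c2ccoc2)OC1=O | intermediate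
12 | lactol of 11 (C8 hemiacetal, both anomers) | CC1=C(O[Si](CC)(CC)CC)C[C@@H](O[Si](C)(C)C(C)(C)C)C[C@@H]1[C@@]1(C)C[C@H](c2ccoc2)OC1O | intermediate
13 | silyl enol ether with C9 bearing methyl, vinyl and the (R)-2-(furan-3-yl)-2-hydroxyethyl group | CC1=C(O[Si](CC)(CC)CC)C[C@@H](O[Si](C)(C)C(C)(C)C)C[C@@H]1[C@](C)(C=C)C[C@@H](O)c1ccoc1 | intermediate
14 | (R)-2-methylbutanoic acid | CC[C@@H](C)C(=O)O | starting material
15 | (R)-2-methylbutanoate of 13 | CC1=C(O[Si](CC)(CC)CC)C[C@@H](O[Si](C)(C)C(C)(C)C)C[C@@H]1[C@](C)(C=C)C[C@@H](OC(=O)[C@H](C)CC)c1ccoc1 | intermediate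
16 | cyclohexanone with quaternary C5 (methyl, prenyl); prenyl trans to the C10 substituent; C2 silyloxy trans to the C10 substituent | CC(C)=CC[C@@]1(C)C(=O)C[C@@H](O[Si](C)(C)C(C)(C)C)C[C@@H]1[C@](C)(C=C)C[C@@H](OC(=O)[C@H](C)CC)c1ccoc1 | intermediate
17 | diol from the prenyl group of 16 (both carbinol epimers) | CC(C)(O)C(O)C[C@@]1(C)C(=O)C[C@@H](O[Si](C)(C)C(C)(C)C)C[C@@H]1[C@](C)(C=C)C[C@@H](OC(=O)[C@H](C)CC)c1ccoc1 | intermediate
18 | keto aldehyde: C5 carries methyl and CH2CHO (C6–C7) | O=CC[C@@]1(C)C(=O)C[C@@H](O[Si](C)(C)C(C)(C)C)C[C@@H]1[C@](C)(C=C)C[C@@H](OC(=O)[C@H](C)CC)c1ccoc1 | intermediate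
19 | (E)-N-tosylhydrazone of the C7 aldehyde of 18 | Cc1ccc(cc1)S(=O)(=O)N/N=C/C[C@@]1(C)C(=O)C[C@@H](O[Si](C)(C)C(C)(C)C)C[C@@H]1[C@](C)(C=C)C[C@@H](OC(=O)[C@H](C)CC)c1ccoc1 | intermediate
20 | ring-B-closed N-alkyl-N′-tosylhydrazine (hydrazine on C7, either epimer) | C[C@@H]1C(NNS(=O)(=O)c3ccc(C)cc3)C[C@@]2(C)C(=O)C[C@@H](O[Si](C)(C)C(C)(C)C)C[C@@H]2[C@@]1(C)C[C@@H](OC(=O)[C@H](C)CC)c1ccoc1 | intermediate
21 | trans-fused decalone: C4 ketone, axial C2 silyloxy, C17 equatorial and cis to C20, C19 cis to C20 | C[C@@H]1CC[C@@]2(C)C(=O)C[C@@H](O[Si](C)(C)C(C)(C)C)C[C@@H]2[C@@]1(C)C[C@@H](OC(=O)[C@H](C)CC)c1ccoc1 | intermediate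
22 | trans-fused C2=C3 enone (C4 ketone) | C[C@@H]1CC[C@@]2(C)C(=O)C=CC[C@@H]2[C@@]1(C)C[C@@H](OC(=O)[C@H](C)CC)c1ccoc1 | intermediate
23 | trans-fused dienyl triflate (C1=C2, C3=C4–OTf) | C[C@@H]1CC[C@@]2(C)C(OS(=O)(=O)C(F)(F)F)=CC=C[C@@H]2[C@@]1(C)C[C@@H](OC(=O)[C@H](C)CC)c1ccoc1 | intermediate
24 | methyl (5R,8R,9S,10R,12R)-15,16-epoxy-12-[(2R)-2-methylbutanoyloxy]cleroda-1,3,13(16),14-tetraen-18-oate | C[C@@H]1CC[C@@]2(C)C(C(=O)OC)=CC=C[C@@H]2[C@@]1(C)C[C@@H](OC(=O)[C@H](C)CC)c1ccoc1 | intermediate
25 | ten-membered 1(10),2,4-triene ester: ring-trans at C1(10) and C4, ring-cis at C2, methyl on C5; (8R,9S,12R) | COC(=O)C1=C(C)\CC[C@@H](C)[C@](C)(C[C@@H](OC(=O)[C@H](C)CC)c2ccoc2)/C=C/C=C\1 | intermediate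
26 | CNP0305973.1: methyl (1Z,3E,8R,9S,12R)-15,16-epoxy-12-[(2R)-2-methylbutanoyloxy]-5,10-secocleroda-1,3,5(19),13(16),14-pentaen-18-oate | C=C1CC[C@@H](C)[C@](C)(C[C@@H](OC(=O)[C@H](C)CC)c2ccoc2)C/C=C\C=C/1C(=O)OC | target

**Step count and risks**

Total step count: 15. Longest linear sequence: 13 steps (steps 3–5, then 6–15).

Steps most likely to fail:

1. Step 15. Thermal disrotatory reclosure of triene 25 to a cis-fused diene ester may outrun the [1,7]-hydrogen shift, and 25 and 26 may react further under the lamp (E/Z isomerisation, other ring closures). Fallback, a purely thermal funnel that sets out from 24 and comes back at 26: 24 is irradiated at −20 °C only to the stationary state and the triene is left to close in the dark to the cis-fused diene ester F1 (drawn as the 10-epimer of 24). F1 is isolated and heated on its own (degassed PhMe, sealed tube, 110–130 °C). Thermal disrotatory opening of a cis-fused cyclohexadiene gives the same ring-trans triene 25 reversibly, and the hydrogen shift drains it to 26.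

2. Step 12. The C8 radical may be reduced before it cyclises, may add reversibly to the C4 ketone or to the furan, or may close with low facial selectivity at C8. Fallback, a tin hydride cyclisation with reversed roles that sets out from 18 and comes back at 21: the aldehyde is reduced selectively with NaBH(OAc)3 to the primary alcohol F2, which is converted with I2, PPh3 and imidazole into the primary iodide F3. Slow addition of Bu3SnH with AIBN (PhH, 80 °C) generates the C7 radical, which closes ring B by 6-exo-trig attack on C8 of the vinyl group through the same chair; the exocyclic C17 radical takes up hydrogen to become the methyl group.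

3. Step 10. O-alkylation, proton transfer with enolate equilibration (and loss of the C2 silyloxy group), or low conversion at the crowded tetrasubstituted enolate. Fallback, a palladium-catalysed allylic alkylation of the silyl enol ether (Tsuji–Trost type) that sets out from 15 and comes back at 16: methyl prenyl carbonate, Pd2(dba)3 and dppe in THF generate a prenyl palladium complex and methoxide, which frees the enolate at silicon; the enolate should attack the unsubstituted allyl terminus on the face anti to the C10 substituent. This fallback makes no new compound (F0).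

**Further compounds**

F1 | step 15 | cis-fused diene ester, 10-epimer of 24 | C[C@@H]1CC[C@@]2(C)C(C(=O)OC)=CC=C[C@H]2[C@@]1(C)C[C@@H](OC(=O)[C@H](C)CC)c1ccoc1
F2 | step 12 | primary alcohol from 18 (CH2CH2OH arm on C5) | OCC[C@@]1(C)C(=O)C[C@@H](O[Si](C)(C)C(C)(C)C)C[C@@H]1[C@](C)(C=C)C[C@@H](OC(=O)[C@H](C)CC)c1ccoc1
F3 | step 12 | primary iodide from F2 (CH2CH2I arm on C5) | ICC[C@@]1(C)C(=O)C[C@@H](O[Si](C)(C)C(C)(C)C)C[C@@H]1[C@](C)(C=C)C[C@@H](OC(=O)[C@H](C)CC)c1ccoc1
F0 | step 10 | none | none
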